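**Retrosynthetic overview**
- The seven-membered ring is made last: one carbon is inserted between C=O and the alkenyl carbon of a trans-fused 6-methylhydrindenone that already carries the silyl-protected vanillate.
- That enone comes from singlet-oxygen ene oxidation of a trans-fused cyclohexene, itself closed by ring-closing metathesis of trans vinyl and 2-methylallyl-carbinol arms on a cyclopentane.
- The ester is made by Pd carbonylative coupling of the secondary alcohol, CO and a 4-bromoguaiacol silyl ether (catechol → guaiacol → bromide).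
- The cyclopentane with all four stereocentres comes from enantioselective conjugate addition of a 1-silylvinyl alane to 3-methylcyclopent-2-enone with aldol trapping by 3-methylbut-3-enal, then iPrMgCl addition and protodesilylation.
- Ring order: five-membered ring (bought) → six-membered ring (metathesis) → expanded to seven.

Assumption: the enantiomer of the chiral carbene ligand in step 4 is the one that gives the S quaternary centre; MeI, CO, iPrMgCl and TMSCHN2 are bought reagents.

**Route**

Step 1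
Reactants: 1 catechol
Product: 2 guaiacol (2-methoxyphenol)
Conditions: MeI (1.0 equiv), K2CO3 (1.0 equiv), acetone, reflux
Reagents that add atoms: iodomethane, CI
Why: Williamson O-methylation with one equivalent of MeI gives mainly the mono-ether, which is separated from a little veratrole and recovered catechol by distillation; no stereocentre is involved.

Step 2
Reactants: 2 guaiacol
Product: 4 (4-bromo-2-methoxyphenoxy)(tert-butyl)dimethylsilane, via 4-bromo-2-methoxyphenol 3 (not isolated)
Conditions: NBS, MeCN, −10 °C; then imidazole, TBSCl, 0 °C → rt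
Reagents that add atoms: N-bromosuccinimide, O=C1CCC(=O)N1Br; tert-butyl(chloro)dimethylsilane, CC(C)(C)[Si](C)(C)Cl
Why: Electrophilic aromatic bromination with NBS goes para to the free hydroxyl, the strongest director, and silylation of the phenol in the same flask protects it for the later palladium, singlet-oxygen and diazo steps.

Step 3
Reactants: 5 3-methylbut-3-en-1-ol
Product: 6 3-methylbut-3-enal
Conditions: Dess–Martin periodinane, pyridine, CH2Cl2, 0 °C; cold filtered solution used at once
Reagents that add atoms: none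
Why: Buffered Dess–Martin oxidation gives the β,γ-unsaturated aldehyde without acid or base strong enough to move the double bond into conjugation, and the volatile product is used directly.

Step 4
Reactants: 7 3-methylcyclopent-2-en-1-one; 8 ethynyltrimethylsilane; 6 3-methylbut-3-enal
Product: 11 (2S,3S)-2-[(1S)-1-hydroxy-3-methylbut-3-en-1-yl]-3-methyl-3-[1-(trimethylsilyl)ethenyl]cyclopentan-1-one, via alkenylalane 9 (not isolated), via aluminium enolate 10 (not isolated)
Conditions: 8, iBu2AlH, hexane/THF, 55 °C; then 7, Cu(OTf)2 (5 mol%), chiral sulfonate-bearing imidazolinium salt (carbene precursor, 6 mol%), THF, −78 → −15 °C; then 6 (3 equiv), −78 °C; aq. NH4Cl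
Reagents that add atoms: diisobutylaluminium hydride, CC(C)C[AlH]CC(C)C
Why: cis-Hydroalumination places aluminium on the silicon-bearing carbon, copper-catalysed enantioselective conjugate addition transfers the bulky 1-silylvinyl group to C-3 (S), and the regiodefined E-enolate then undergoes aldol addition to 6 through a Zimmerman–Traxler chair on the face away from the silylvinyl group, which fixes C-2 (S, trans to silylvinyl, cis to methyl) and the anti carbinol centre (1′S).

Step 5
Reactants: 11 the aldol ketone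
Product: 12 (1R,2S,3S)-2-[(1S)-1-hydroxy-3-methylbut-3-en-1-yl]-3-methyl-1-(propan-2-yl)-3-[1-(trimethylsilyl)ethenyl]cyclopentan-1-ol
Conditions: iPrMgCl (3 equiv), LaCl3·2LiCl (1 equiv), THF, −20 → 0 °C
Reagents that add atoms: isopropylmagnesium chloride, CC(C)[Mg]Cl
Why: Lanthanum-promoted Grignard 1,2-addition avoids enolisation and β-hydride reduction, and the nucleophile attacks the chelated β-alkoxy cyclopentanone anti to the C-2 side chain, so the new tertiary hydroxyl (1R) ends up cis to that chain and to the methyl group.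

Step 6
Reactants: 12 the silylvinyl diol
Product: 13 (1R,2S,3R)-3-ethenyl-2-[(1S)-1-hydroxy-3-methylbut-3-en-1-yl]-3-methyl-1-(propan-2-yl)cyclopentan-1-ol
Conditions: Bu4NF·3H2O (5 equiv), DMSO, 80 °C
Reagents that add atoms: none
Why: Fluoride-promoted protodesilylation of the vinylsilane, assisted by the neighbouring alkoxide (Brook-type silyl transfer from carbon to oxygen), unmasks the vinyl group under non-acidic conditions that spare the acid-labile 1,1-disubstituted alkene and touch no stereocentre.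

Step 7
Reactants: 13 the vinyl diol; 4 the aryl bromide
Product: 14 (1S)-1-[(1S,2R,5R)-5-ethenyl-2-hydroxy-5-methyl-2-(propan-2-yl)cyclopentyl]-3-methylbut-3-en-1-yl 4-[(tert-butyldimethylsilyl)oxy]-3-methoxybenzoate
Conditions: Pd(OAc)2 (5 mol%), Xantphos (7.5 mol%), CO (1 atm), Et3N, DMAP (0.5 equiv), toluene, 90 °C
Reagents that add atoms: carbon monoxide, [C-]#[O+]
Why: Palladium-catalysed alkoxycarbonylation (oxidative addition of the aryl bromide, CO insertion, alcoholysis of the acyl-palladium) builds the benzoate on the secondary hydroxyl with retention at the carbinol carbon, the hindered tertiary hydroxyl staying free.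

Step 8
Reactants: 14 the diene ester
Product: 15 (3R,3aS,4S,7aR)-3-hydroxy-6,7a-dimethyl-3-(propan-2-yl)-2,3,3a,4,5,7a-hexahydro-1H-inden-4-yl 4-[(tert-butyldimethylsilyl)oxy]-3-methoxybenzoate
Conditions: second-generation Grubbs catalyst RuCl2(=CHPh)(H2IMes)(PCy3) (5 mol%), toluene, 80 °C
Reagents that add atoms: none
Why: Ring-closing metathesis joins the vinyl and 2-methylallyl groups, which sit trans on the cyclopentane, into the trans-fused cyclohexene with a trisubstituted alkene and loses ethene, leaving all four stereocentres as set.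

Step 9
Reactants: 15 the trans-fused cyclohexene
Product: 17 (3R,3aS,4S,7aS)-3-hydroxy-6,7a-dimethyl-7-oxo-3-(propan-2-yl)-2,3,3a,4,7,7a-hexahydro-1H-inden-4-yl 4-[(tert-butyldimethylsilyl)oxy]-3-methoxybenzoate, via allylic hydroperoxide 16 (not isolated)
Conditions: O2, visible light, tetraphenylporphyrin (cat.), CH2Cl2, 0 °C; then Ac2O, pyridine, DMAP (cat.), 0 °C → rt
Reagents that add atoms: dioxygen, O=O
Why: In the Schenck ene reaction singlet oxygen can bond only to C-7, because the alternative mode would need an allylic hydrogen on the quaternary C-7a, so the double bond shifts to C-5/C-6, and acetylation of the hydroperoxide with base-induced elimination (Kornblum–DeLaMare-type dehydration) gives the transposed enone, the transient C-7 stereocentre being destroyed.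

Step 10
Reactants: 17 the 6-methylhydrindenone
Product: 19 (3R,3aS,4S,8aS)-3-hydroxy-6,8a-dimethyl-8-oxo-3-(propan-2-yl)-1,2,3,3a,4,5,8,8a-octahydroazulen-4-yl 4-hydroxy-3-methoxybenzoate, via alpha-silyl ketone 18 (not isolated)
Conditions: TMSCHN2 (2.5 equiv), Sc(OTf)3 (10 mol%), CH2Cl2, −40 → 0 °C; then 48% aq. HF, MeCN, 0 °C → rt
Reagents that add atoms: (trimethylsilyl)diazomethane, C[Si](C)(C)C=[N+]=[N-]
Why: Proposed new method: Lewis-acid-activated 1,2-addition of the diazo carbon to the enone carbonyl is followed by loss of N2 with 1,2-shift of the sp2 carbon C-6 (a better migrating group and less hindered than the quaternary C-7a), which inserts one ring carbon and gives an α-silyl β,γ-enone that is also an allylsilane, so that acid removes silicon and brings the double bond into conjugation (SE2′ protonation or via the dienol) while HF also frees the phenol and no stereocentre is touched; the closest known reaction type is the Tiffeneau–Demjanov-type homologation of saturated cyclic ketones with TMSCHN2 under BF3 or Sc(OTf)3 catalysis, which has not been shown for 2-alkylcyclohex-2-enones with an α′-quaternary centre and alkenyl migration.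

**Compound list**
1 | catechol | Oc1ccccc1O | starting material
2 | guaiacol (2-methoxyphenol) | COc1ccccc1O | intermediate
3 | 4-bromo-2-methoxyphenol | COc1cc(Br)ccc1O | intermediate (not isolated)
4 | (4-bromo-2-methoxyphenoxy)(tert-butyl)dimethylsilane | COc1cc(Br)ccc1O[Si](C)(C)C(C)(C)C | intermediate
5 | 3-methylbut-3-en-1-ol | CC(=C)CCO | starting material
6 | 3-methylbut-3-enal | CC(=C)CC=O | intermediate
7 | 3-methylcyclopent-2-en-1-one | CC1=CC(=O)CC1 | starting material
8 | ethynyltrimethylsilane | C#C[Si](C)(C)C | starting material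
9 | diisobutyl[1-(trimethylsilyl)ethenyl]alumane | C=C([Si](C)(C)C)[Al](CC(C)C)CC(C)C | intermediate (not isolated)
10 | diisobutyl({(3S)-3-methyl-3-[1-(trimethylsilyl)ethenyl]cyclopent-1-en-1-yl}oxy)alumane | C[C@]1(C(=C)[Si](C)(C)C)CCC(O[Al](CC(C)C)CC(C)C)=C1 | intermediate (not isolated)
11 | (2S,3S)-2-[(1S)-1-hydroxy-3-methylbut-3-en-1-yl]-3-methyl-3-[1-(trimethylsilyl)ethenyl]cyclopentan-1-one | C=C(C)C[C@H](O)[C@@H]1[C@@](C)(C(=C)[Si](C)(C)C)CCC1=O | intermediate
12 | (1R,2S,3S)-2-[(1S)-1-hydroxy-3-methylbut-3-en-1-yl]-3-methyl-1-(propan-2-yl)-3-[1-(trimethylsilyl)ethenyl]cyclopentan-1-ol | C=C(C)C[C@H](O)[C@@H]1[C@@](C)(C(=C)[Si](C)(C)C)CC[C@@]1(O)C(C)C | intermediate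
13 | (1R,2S,3R)-3-ethenyl-2-[(1S)-1-hydroxy-3-methylbut-3-en-1-yl]-3-methyl-1-(propan-2-yl)cyclopentan-1-ol | C=C(C)C[C@H](O)[C@@H]1[C@@](C)(C=C)CC[C@@]1(O)C(C)C | intermediate
14 | (1S)-1-[(1S,2R,5R)-5-ethenyl-2-hydroxy-5-methyl-2-(propan-2-yl)cyclopentyl]-3-methylbut-3-en-1-yl 4-[(tert-butyldimethylsilyl)oxy]-3-methoxybenzoate | COc1cc(C(=O)O[C@@H](CC(C)=C)[C@@H]2[C@@](C)(C=C)CC[C@@]2(O)C(C)C)ccc1O[Si](C)(C)C(C)(C)C | intermediate
15 | (3R,3aS,4S,7aR)-3-hydroxy-6,7a-dimethyl-3-(propan-2-yl)-2,3,3a,4,5,7a-hexahydro-1H-inden-4-yl 4-[(tert-butyldimethylsilyl)oxy]-3-methoxybenzoate | COc1cc(C(=O)O[C@H]2CC(C)=C[C@@]3(C)CC[C@@](O)(C(C)C)[C@H]23)ccc1O[Si](C)(C)C(C)(C)C | intermediate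
16 | (3R,3aS,4S,7R,7aS)-7-hydroperoxy-3-hydroxy-6,7a-dimethyl-3-(propan-2-yl)-2,3,3a,4,7,7a-hexahydro-1H-inden-4-yl 4-[(tert-butyldimethylsilyl)oxy]-3-methoxybenzoate (oxygen delivered to the face opposite the 7a-methyl) | COc1cc(C(=O)O[C@H]2C=C(C)[C@@H](OO)[C@@]3(C)CC[C@@](O)(C(C)C)[C@H]23)ccc1O[Si](C)(C)C(C)(C)C | intermediate (not isolated)
17 | (3R,3aS,4S,7aS)-3-hydroxy-6,7a-dimethyl-7-oxo-3-(propan-2-yl)-2,3,3a,4,7,7a-hexahydro-1H-inden-4-yl 4-[(tert-butyldimethylsilyl)oxy]-3-methoxybenzoate | COc1cc(C(=O)O[C@H]2C=C(C)C(=O)[C@@]3(C)CC[C@@](O)(C(C)C)[C@H]23)ccc1O[Si](C)(C)C(C)(C)C | intermediate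
18 | (3R,3aS,4S,8aS)-3-hydroxy-6,8a-dimethyl-8-oxo-3-(propan-2-yl)-7-(trimethylsilyl)-1,2,3,3a,4,7,8,8a-octahydroazulen-4-yl 4-[(tert-butyldimethylsilyl)oxy]-3-methoxybenzoate (C-7 epimers, centre lost in the same flask) | COc1cc(C(=O)O[C@H]2C=C(C)C([Si](C)(C)C)C(=O)[C@@]3(C)CC[C@@](O)(C(C)C)[C@H]23)ccc1O[Si](C)(C)C(C)(C)C | intermediate (not isolated)
19 | (3R,3aS,4S,8aS)-3-hydroxy-6,8a-dimethyl-8-oxo-3-(propan-2-yl)-1,2,3,3a,4,5,8,8a-octahydroazulen-4-yl 4-hydroxy-3-methoxybenzoate | COc1cc(C(=O)O[C@H]2CC(C)=CC(=O)[C@@]3(C)CC[C@@](O)(C(C)C)[C@H]23)ccc1O | target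

**Totals and weak points**

Total step count: 10. Longest linear sequence: 8 steps (5 → 6 → 11 → 12 → 13 → 14 → 15 → 17 → 19).

Step 10 (the proposed ring expansion) is the most likely to fail. The quaternary carbon may migrate instead, the diazo compound may add across the C=C bond, or the allylsilane 18 may lose the benzoate by 1,4-elimination. The fallback uses known chemistry, sets out from 17 and comes back at 19. 1,4-Hydrosilylation of 17 (Et3SiH, RhCl(PPh3)3, toluene, 50 °C) gives the triethylsilyl enol ether F6. Furukawa cyclopropanation (Et2Zn, CH2I2, CH2Cl2, 0 °C) on the face opposite the angular methyl gives the siloxycyclopropane F7. FeCl3 in DMF at 0 °C opens the internal cyclopropane bond through the alkoxy radical (Saegusa ring expansion) to the β-chloro cycloheptanone F8. NaOAc in MeOH then eliminates HCl to the silyl-protected enone F9, and 48% aq. HF in MeCN frees the phenol to give 19.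

Step 4 (three-component conjugate addition–aldol) is the second risk. The aluminium enolate may be too sluggish, the aldehyde may isomerise to the conjugated enal, or the facial selectivity may be poor. The fallback sets out from 10 and comes back at 11. The conjugate addition mixture is quenched with Me3SiOTf and the trimethylsilyl enol ether F1 is isolated, so that ee can be checked. MeLi in THF at 0 °C then regenerates the regiodefined enolate as the lithium enolate F2 (Stork's method). Its aldol reaction with 6 at −78 °C gives 11 after chromatography.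

Step 9 (Schenck ene oxidation) is the third risk. Hydrogen abstraction from the methyl group instead of the ring CH2 would give the exocyclic methylene isomer. The fallback sets out from 15 and comes back at 17. Hydroboration (BH3·SMe2, THF, 0 °C) on the face opposite the angular methyl gives the alkylborane F3. Oxidation with NaBO3 gives the secondary alcohol F4. Excess IBX in DMSO at 75 °C oxidises it to the ketone F5 and dehydrogenates this in the same flask to 17; the regiochemistry is fixed because only C-6 carries an α-hydrogen.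

Further compounds
F1 | step 4 | trimethyl({(3S)-3-methyl-3-[1-(trimethylsilyl)ethenyl]cyclopent-1-en-1-yl}oxy)silane | C[C@]1(C(=C)[Si](C)(C)C)CCC(O[Si](C)(C)C)=C1
F2 | step 4 | lithium (3S)-3-methyl-3-[1-(trimethylsilyl)ethenyl]cyclopent-1-en-1-olate | C[C@]1(C(=C)[Si](C)(C)C)CCC(O[Li])=C1
F3 | step 9 | (3R,3aS,4S,6S,7R,7aR)-7-boranyl-3-hydroxy-6,7a-dimethyl-3-(propan-2-yl)octahydro-1H-inden-4-yl 4-[(tert-butyldimethylsilyl)oxy]-3-methoxybenzoate | COc1cc(C(=O)O[C@H]2C[C@H](C)[C@@H](B)[C@@]3(C)CC[C@@](O)(C(C)C)[C@H]23)ccc1O[Si](C)(C)C(C)(C)C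
F4 | step 9 | (3R,3aS,4S,6S,7R,7aS)-3,7-dihydroxy-6,7a-dimethyl-3-(propan-2-yl)octahydro-1H-inden-4-yl 4-[(tert-butyldimethylsilyl)oxy]-3-methoxybenzoate | COc1cc(C(=O)O[C@H]2C[C@H](C)[C@@H](O)[C@@]3(C)CC[C@@](O)(C(C)C)[C@H]23)ccc1O[Si](C)(C)C(C)(C)C
F5 | step 9 | (3R,3aS,4S,6S,7aS)-3-hydroxy-6,7a-dimethyl-7-oxo-3-(propan-2-yl)octahydro-1H-inden-4-yl 4-[(tert-butyldimethylsilyl)oxy]-3-methoxybenzoate | COc1cc(C(=O)O[C@H]2C[C@H](C)C(=O)[C@@]3(C)CC[C@@](O)(C(C)C)[C@H]23)ccc1O[Si](C)(C)C(C)(C)C
F6 | step 10 | (3R,3aS,4S,7aS)-3-hydroxy-6,7a-dimethyl-3-(propan-2-yl)-7-[(triethylsilyl)oxy]-2,3,3a,4,5,7a-hexahydro-1H-inden-4-yl 4-[(tert-butyldimethylsilyl)oxy]-3-methoxybenzoate | COc1cc(C(=O)O[C@H]2CC(C)=C(O[Si](CC)(CC)CC)[C@@]3(C)CC[C@@](O)(C(C)C)[C@H]23)ccc1O[Si](C)(C)C(C)(C)C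
F7 | step 10 | 6,7-methano adduct of F6 (siloxycyclopropane with the CH2 bridge on the face opposite the 7a-methyl) | COc1cc(C(=O)O[C@H]2C[C@@]4(C)C[C@@]4(O[Si](CC)(CC)CC)[C@@]3(C)CC[C@@](O)(C(C)C)[C@H]23)ccc1O[Si](C)(C)C(C)(C)C
F8 | step 10 | (3R,3aS,4S,8aS)-6-chloro-3-hydroxy-6,8a-dimethyl-8-oxo-3-(propan-2-yl)decahydroazulen-4-yl 4-[(tert-butyldimethylsilyl)oxy]-3-methoxybenzoate (C-6 epimers) | COc1cc(C(=O)O[C@H]2CC(C)(Cl)CC(=O)[C@@]3(C)CC[C@@](O)(C(C)C)[C@H]23)ccc1O[Si](C)(C)C(C)(C)C
F9 | step 10 | (3R,3aS,4S,8aS)-3-hydroxy-6,8a-dimethyl-8-oxo-3-(propan-2-yl)-1,2,3,3a,4,5,8,8a-octahydroazulen-4-yl 4-[(tert-butyldimethylsilyl)oxy]-3-methoxybenzoate | COc1cc(C(=O)O[C@H]2CC(C)=CC(=O)[C@@]3(C)CC[C@@](O)(C(C)C)[C@H]23)ccc1O[Si](C)(C)C(C)(C)C
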